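**Plan**

- Retrosynthesis: the C4 carbonyl oxygen is traced back to a C4–Cl bond, the N1–CH3 bond is cut next, and last the bond between C2 of the pyridine ring and C1′ of the tetradecyl chain.
- Forward: the quinoline bicycle is bought intact as 4-chloroquinoline and no ring is built. The chain is joined first, by radical decarboxylative alkylation with pentadecanoic acid (the C15 acid delivers the C14 radical). N1 is then methylated, and finally chloride at C4 is exchanged for oxygen.
- Enabling feature: the C2–H of the pyridine ring, α to N1, is the only site left open to a nucleophilic alkyl radical once N1 is protonated and C4 carries chlorine. That chlorine later becomes the carbonyl oxygen site.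
- Stereochemistry: the target has no stereocentre and no configured double bond, so nothing has to be set.

Key step: step 1

Remark: the target is taken as the neutral 1-methyl-4-quinolone drawn in the SMILES; no protecting group is needed anywhere in the route.

**Step 1**
Reactants: 1 4-chloroquinoline; 2 pentadecanoic acid (2.5 equiv)
Product: 3 4-chloro-2-tetradecylquinoline
Conditions: AgNO3 (0.2 equiv), (NH4)2S2O8 (3 equiv), CF3CO2H (1 equiv), MeCN/H2O 1:1, 75 °C; basic work-up to remove excess fatty acid
Reagents that add atoms: none
Why: Persulfate raises monovalent silver to divalent silver, which oxidises the carboxylate of 2 to an acyloxy radical that loses CO2 and leaves the primary tetradecyl radical. This nucleophilic radical should add to C2 of N-protonated 1, the electron-poor carbon α to N1 that still bears hydrogen, and the adduct radical cation is then oxidised and deprotonated so that the pyridine ring regains aromaticity. The closest known reaction type is the silver/persulfate decarboxylative Minisci alkylation of 4-substituted quinolines. No ring is closed and no stereocentre is formed. The step needs C2-over-C4 selectivity and monoalkylation: the chlorine occupies C4, the benzo ring is not activated towards nucleophilic radicals, and after one alkylation no activated C–H remains. The C4–Cl bond is expected to tolerate the warm, dilute acid for the reaction time and is kept as the handle for the later oxygen.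

**Step 2**
Reactants: 3 4-chloro-2-tetradecylquinoline
Product: 4 4-chloro-1-methyl-2-tetradecylquinolinium trifluoromethanesulfonate
Conditions: MeOTf (1.3 equiv), CH2Cl2, 0 °C to 40 °C; evaporate, triturate with Et2O/hexane
Reagents that add atoms: methyl trifluoromethanesulfonate, COS(=O)(=O)C(F)(F)F
Why: Quaternisation (Menshutkin-type N-alkylation) of the quinoline nitrogen with a powerful methylating agent should overcome the hindrance from the C2 chain and the deactivation by the C4 chlorine, and the non-nucleophilic triflate counter-ion leaves the C4–Cl bond untouched.

**Step 3**
Reactants: 4 4-chloro-1-methyl-2-tetradecylquinolinium trifluoromethanesulfonate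
Product: 5 1-methyl-2-tetradecylquinolin-4(1H)-one (target)
Conditions: NaOH (1 M aq, 3 equiv), THF, 0 °C to rt; solution of 4 added slowly to the base
Reagents that add atoms: sodium hydroxide, [Na+].[OH-]
Why: Nucleophilic aromatic substitution by addition–elimination at C4 of the N-methylquinolinium (a vinylogous chloroiminium) should replace chloride by hydroxide, and loss of the O–H proton gives the neutral 4-quinolone; adding 4 to excess base keeps the quinolinium concentration low and so disfavours self-condensation.

**Compound list**
1 | 4-chloroquinoline | Clc1ccnc2ccccc12 | starting material
2 | pentadecanoic acid | CCCCCCCCCCCCCCC(=O)O | starting material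
3 | 4-chloro-2-tetradecylquinoline | CCCCCCCCCCCCCCc1cc(Cl)c2ccccc2n1 | intermediate
4 | 4-chloro-1-methyl-2-tetradecylquinolinium trifluoromethanesulfonate | CCCCCCCCCCCCCCc1cc(Cl)c2ccccc2[n+]1C.[O-]S(=O)(=O)C(F)(F)F | intermediate
5 | 1-methyl-2-tetradecylquinolin-4(1H)-one | CCCCCCCCCCCCCCc1cc(=O)c2ccccc2n1C | target

**Totals**
Total step count: 3
Longest linear sequence: 3 steps (1 → 3 → 4 → 5)

**Steps most likely to fail, with fallbacks**

Step 1 (key step). The waxy C15 acid may partition poorly into the aqueous oxidant phase, so radical generation and capture by the quinolinium could stall at low conversion. Slow acid hydrolysis of the C4–Cl bond would also release chloride and remove the silver catalyst as AgCl. The fallback forms the same C2–C1′ bond by a polar instead of a radical path and sets out from 1. Oxidation of 1 with mCPBA in CH2Cl2 should give 4-chloroquinoline 1-oxide F1. Tetradecylmagnesium bromide (from 1-bromotetradecane and Mg) in THF at −40 °C is expected to add to C2, the oxygen-directed position, giving racemic 4-chloro-2-tetradecyl-1,2-dihydroquinolin-1-ol F2 as its magnesium salt, which is not isolated. Warming with acetic anhydride acetylates the N–O oxygen and eliminates acetic acid across N1–C2, restoring the aromatic ring. The route is rejoined at 3.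

Step 3. Hydroxide may deprotonate the side-chain CH2 attached to C2 of the quinolinium instead of attacking C4. The resulting enamine-type anhydrobase could then condense at C4 of unreacted salt (cyanine-type dimerisation) in competition with the wanted substitution. The fallback introduces the oxygen under acid, where no anhydrobase can form, and sets out from 3. Refluxing 3 in aqueous acetic acid should hydrolyse the C4–Cl bond to give 2-tetradecylquinolin-4(1H)-one F5. Deprotonation with NaH in DMF and alkylation with iodomethane is then expected to methylate the ambident anion mainly on nitrogen. The route is rejoined at 5, the target, without passing through 4.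

Step 2. Quaternisation may stay incomplete because N1 is flanked by the C2 chain and the peri C8–H and is made less nucleophilic by the C4 chlorine. The fallback first turns the chlorine into a donor group and sets out from 3. NaOMe in MeOH at reflux should displace chloride to give 4-methoxy-2-tetradecylquinoline F3, whose nitrogen is more nucleophilic through donation from the methoxy group. Heating F3 with iodomethane in MeCN in a sealed tube at about 100 °C is expected to form 4-methoxy-1-methyl-2-tetradecylquinolinium iodide F4 in the flask. Iodide then removes the O-methyl group by SN2 attack, which is the known thermal O-to-N methyl transfer of 4-methoxyquinolines. The route is rejoined at 5, the target, without passing through 4.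

**Further compounds**
F1 | step 1 | 4-chloroquinoline 1-oxide | [O-][n+]1ccc(Cl)c2ccccc12
F2 | step 1 | 4-chloro-2-tetradecyl-1,2-dihydroquinolin-1-ol (racemic) | CCCCCCCCCCCCCCC1C=C(Cl)c2ccccc2N1O
F3 | step 2 | 4-methoxy-2-tetradecylquinoline | CCCCCCCCCCCCCCc1cc(OC)c2ccccc2n1
F4 | step 2 | 4-methoxy-1-methyl-2-tetradecylquinolinium iodide | CCCCCCCCCCCCCCc1cc(OC)c2ccccc2[n+]1C.[I-]
F5 | step 3 | 2-tetradecylquinolin-4(1H)-one | CCCCCCCCCCCCCCc1cc(=O)c2ccccc2[nH]1
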